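The route rests on cutting ring B of the labdane at C5–C10 and C8–C9. Ring B is a cyclohexene whose adjacent stereocentres C5, C10 and C9 sit around the A/B fusion. Its C7–C8 alkene can be derived from a temporary oxygen at C6, which is the pattern of an intramolecular Diels–Alder adduct. Acyclic trienone 23 already holds the C3 silyl ether and the complete side chain. In it a (Z,E)-2-silyloxy diene (C5–C8) is tied by C4–C1 to an (E)-enone (C9=C10, C11=O). Heating 23 should form both bonds, both rings and all three stereocentres at once. Afterwards C11 and then C6 are deoxygenated separately.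

Key step: step 14

Assumption: labdane numbering is used (C17 on C8, C18/C19 on C4, C20 on C10, C16 on C13) and TBS = tert-butyldimethylsilyl; the carbinol centres created in 15, 25 and 26 form as epimer mixtures, are destroyed later and are drawn without configuration.

Step 1
Reactants: 1 pent-4-yn-1-ol
Product: 3 (E)-5-iodo-4-methylpent-4-en-1-ol, via alkenylalane 2 (not isolated)
Conditions: Me3Al (3 equiv), Cp2ZrCl2 (0.25 equiv), CH2Cl2, 0 °C to rt; then I2, THF, −30 °C
Reagents that add atoms: trimethylaluminium, C[Al](C)C; iodine, II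
Why: Negishi zirconium-catalysed carboalumination adds methyl and aluminium syn across the terminal alkyne with the metal at the terminus, and iodinolysis with retention fixes the (E)-alkene in which the future C20 methyl is cis to the future C11.

Step 2
Reactants: 3 (E)-5-iodo-4-methylpent-4-en-1-ol
Product: 4 (E)-5-iodo-4-methylpent-4-enal
Conditions: TEMPO (10 mol %), PhI(OAc)2, CH2Cl2, rt
Reagents that add atoms: none
Why: The oxoammonium-catalysed TEMPO oxidation stops at the aldehyde and leaves the alkenyl iodide untouched.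

Step 3
Reactants: 4 (E)-5-iodo-4-methylpent-4-enal; 5 3-methylbuta-1,2-diene
Product: 8 (4S,7E)-8-iodo-3,3,7-trimethylocta-1,7-dien-4-ol, via prenylborane 6 (not isolated), via borinate 7 (not isolated)
Conditions: 5, (+)-Ipc2BH [from (−)-α-pinene], THF, −25 to 0 °C; then 4, Et2O, −78 °C; NaOH, H2O2, 0 °C to rt
Reagents that add atoms: none
Why: In this Brown reverse prenylation, hydroboration of the allene places boron on the CH2 terminus and the prenylborane adds through its γ-carbon in a closed chair transition state in which the Ipc groups from (−)-α-pinene open the Re face of the aldehyde, which sets C3 as (S) and installs the C4 gem-dimethyl group with the same bond.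

Step 4
Reactants: 8 (4S,7E)-8-iodo-3,3,7-trimethylocta-1,7-dien-4-ol
Product: 9 (4S,7E)-4-(TBSO)-8-iodo-3,3,7-trimethylocta-1,7-diene
Conditions: TBSOTf, 2,6-lutidine, CH2Cl2, 0 °C
Reagents that add atoms: TBSOTf, CC(C)(C)[Si](C)(C)OS(=O)(=O)C(F)(F)F
Why: Silylation with the silyl triflate overcomes the hindrance of the neopentyl-type carbinol and installs the group that later steers the cycloaddition and lasts until step 22.

Step 5
Reactants: 9 (4S,7E)-4-(TBSO)-8-iodo-3,3,7-trimethylocta-1,7-diene
Product: 11 (4S,7E)-4-(TBSO)-8-iodo-3,3,7-trimethyloct-7-en-1-ol, via alkylborane 10 (not isolated)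
Conditions: 9-BBN (1.5 equiv), THF, 0 °C to rt; then NaOH, H2O2, 0 °C
Reagents that add atoms: hydrogen peroxide, OO
Why: Anti-Markovnikov hydroboration–oxidation with 9-BBN selects the monosubstituted alkene over the trisubstituted, iodine-deactivated one, as in substrates prepared for B-alkyl Suzuki couplings, and the C–I bond survives basic peroxide.

Step 6
Reactants: 11 (4S,7E)-4-(TBSO)-8-iodo-3,3,7-trimethyloct-7-en-1-ol
Product: 12 (4S,7E)-4-(TBSO)-8-iodo-3,3,7-trimethyloct-7-enal
Conditions: TEMPO (10 mol %), PhI(OAc)2, CH2Cl2, rt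
Reagents that add atoms: none
Why: The TEMPO oxidation gives the aldehyde (future C6) without over-oxidation, and the quaternary β-carbon excludes elimination of the silyloxy group.

Step 7
Reactants: 12 (4S,7E)-4-(TBSO)-8-iodo-3,3,7-trimethyloct-7-enal; 13 (E)-1-bromoprop-1-ene
Product: 15 (2E,7S,10E)-7-(TBSO)-11-iodo-6,6,10-trimethylundeca-2,10-dien-4-ol, via propenyllithium 14 (not isolated)
Conditions: 13 (1.2 equiv), t-BuLi (2.4 equiv), Et2O, −78 °C; cannulated onto 12, Et2O, −78 °C, short contact; aq NH4Cl
Reagents that add atoms: none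
Why: Bromine–lithium exchange keeps the (E)-geometry, and 1,2-addition of the alkenyllithium to the aldehyde at −78 °C outruns iodine–lithium exchange at the trisubstituted alkenyl iodide, while the new carbinol centre is lost in step 8.

Step 8
Reactants: 15 (2E,7S,10E)-7-(TBSO)-11-iodo-6,6,10-trimethylundeca-2,10-dien-4-ol
Product: 16 (2E,7S,10E)-7-(TBSO)-11-iodo-6,6,10-trimethylundeca-2,10-dien-4-one
Conditions: DMP, CH2Cl2, rt
Reagents that add atoms: none
Why: Dess–Martin oxidation of the allylic alcohol gives the (E)-propenyl ketone under near-neutral conditions without touching C–I or Si–O bonds.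

Step 9
Reactants: 16 (2E,7S,10E)-7-(TBSO)-11-iodo-6,6,10-trimethylundeca-2,10-dien-4-one
Product: 17 (2E,4Z,7S,10E)-4,7-bis(TBSO)-11-iodo-6,6,10-trimethylundeca-2,4,10-triene
Conditions: TBSOTf (1.3 equiv), Et3N (2 equiv), CH2Cl2, −78 to 0 °C; cold aq NaHCO3; Et3N-deactivated silica
Reagents that add atoms: TBSOTf, CC(C)(C)[Si](C)(C)OS(=O)(=O)C(F)(F)F
Why: In this soft enolisation the O-silylated enone normally loses the α′ proton (C5) to give the cross-conjugated 2-silyloxy diene, the (Z)-enol ether forms because the quaternary C4 avoids the vinyl group and so ends up on the outside of the diene, and the robust TBS group is chosen so that the enol ether survives steps 13 to 17.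

Step 10
Reactants: 18 methyl hydrogen (R)-3-methylglutarate
Product: 19 methyl (R)-5-hydroxy-3-methylpentanoate
Conditions: BH3·SMe2, THF, −10 °C to rt; then H2O; used at once
Reagents that add atoms: none
Why: Borane reduces the free acid chemoselectively through an acyloxyborane while the methyl ester stays, so the two arms of the glutarate are told apart (acid arm becomes C14–C15, ester arm C12–C11) and the existing stereocentre becomes C13.

Step 11
Reactants: 19 methyl (R)-5-hydroxy-3-methylpentanoate
Product: 20 methyl (R)-5-(TBSO)-3-methylpentanoate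
Conditions: TBSCl, imidazole, CH2Cl2, 0 °C to rt
Reagents that add atoms: TBSCl, CC(C)(C)[Si](C)(C)Cl
Why: Standard imidazole-promoted silylation of the primary alcohol blocks lactonisation and matches the protecting group at C3 for a single final deprotection.

Step 12
Reactants: 20 methyl (R)-5-(TBSO)-3-methylpentanoate
Product: 21 (R)-5-(TBSO)-N-methoxy-N,3-dimethylpentanamide
Conditions: MeNH(OMe)·HCl, i-PrMgCl (3 equiv), THF, −20 to 0 °C
Reagents that add atoms: N,O-dimethylhydroxylamine hydrochloride, CNOC.Cl
Why: Aminolysis of the ester with the magnesium amide is the direct entry to a Weinreb amide and does not touch C13, which is β to the carbonyl group.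

Step 13
Reactants: 17 (2E,4Z,7S,10E)-4,7-bis(TBSO)-11-iodo-6,6,10-trimethylundeca-2,4,10-triene; 21 (R)-5-(TBSO)-N-methoxy-N,3-dimethylpentanamide
Product: 23 (3R,6E,10S,12Z,14E)-1,10,13-tris(TBSO)-3,7,11,11-tetramethylhexadeca-6,12,14-trien-5-one, via alkenyllithium 22 (not isolated)
Conditions: 17, t-BuLi (2.05 equiv), Et2O, −78 °C; then 21, −78 to −20 °C; pH 7 phosphate buffer; Et3N-deactivated silica
Reagents that add atoms: none
Why: Iodine–lithium exchange with retention of the (E)-geometry followed by the Weinreb ketone synthesis gives the enone directly at the ketone oxidation level through a chelated adduct that prevents over-addition, so the sensitive dienol ether meets neither a Lewis-acidic metal salt nor an oxidant.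

Step 14
Reactants: 23 (3R,6E,10S,12Z,14E)-1,10,13-tris(TBSO)-3,7,11,11-tetramethylhexadeca-6,12,14-trien-5-one
Product: 24 (13R)-3β,6,15-tris(TBSO)-8αH-labd-6-en-11-one
Conditions: toluene (0.01 M), BHT (cat), silylated sealed tube, 180 °C
Reagents that add atoms: none
Why: Heating should trigger a concerted, suprafacial but asynchronous intramolecular Diels–Alder reaction in which the enol-ether carbon C5, the donor end of the diene, bonds to the acceptor β-carbon C10 of the enone slightly ahead of C8–C9, so the crowded quaternary bond joins a donor to an acceptor. The closest known reaction type is the type 1 IMDA of 1,3,9-decatrienes that combine a 2-silyloxy diene and a carbonyl group on the outer dienophile carbon, an established entry to trans-decalins. Ring B is the cyclohexene born from the six reacting carbons (C5 to C8 of the diene, C9 and C10 of the alkene), and ring A results passively, since the C5–C10 bond also ties the ends of the C4–C3–C2–C1 chain, which adopts a chair in the transition state. C9 and C10 follow from stereospecific syn addition to the (E)-alkene (C20 cis to C11), C5 follows from the ketone-endo alignment that puts the outside diene substituent C4 cis to C20 and hence H-5 trans to it, and C8 follows from the (E)-propenyl geometry (C17 cis to C11, a centre erased in step 18). The step needs endo over exo selectivity and one diene face: the endo mode gains from overlap of C11=O with C6–C7 while the tether stays a chair, and the face is fixed by the C3 stereocentre, whose OTBS group stays equatorial, whereas the other face would force it axial against H-1 and H-5. The quaternary C4 blocks 1,5-hydrogen shifts of the diene, and an inverse-demand hetero-Diels–Alder adduct of the enone, should it form, is an allyl vinyl ether that would pass into 24 by Claisen rearrangement.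

Step 15
Reactants: 24 (13R)-3β,6,15-tris(TBSO)-8αH-labd-6-en-11-one
Product: 25 (13R)-3β,6,15-tris(TBSO)-8αH-labd-6-en-11-ol
Conditions: LiAlH4, Et2O, 0 °C
Reagents that add atoms: none
Why: Hydride reduction touches only the C11 ketone because C6 is masked as its silyl enol ether, which removes the acidity of H-9 before any C7–C8 unsaturation exists and so protects C9 from epimerisation, while the new C11 centre is lost in step 17.

Step 16
Reactants: 25 (13R)-3β,6,15-tris(TBSO)-8αH-labd-6-en-11-ol
Product: 26 O-[(13R)-3β,6,15-tris(TBSO)-8αH-labd-6-en-11-yl] S-methyl dithiocarbonate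
Conditions: NaH, imidazole (cat), THF, 0 °C to rt; CS2; then MeI
Reagents that add atoms: carbon disulfide, S=C=S; iodomethane, CI
Why: Xanthate formation, the first half of the Barton–McCombie deoxygenation, works on hindered secondary alkoxides because CS2 is small, and silyl ethers and the hindered enol ether tolerate NaH and MeI.

Step 17
Reactants: 26 O-[(13R)-3β,6,15-tris(TBSO)-8αH-labd-6-en-11-yl] S-methyl dithiocarbonate
Product: 27 (13S)-3β,6,15-tris(TBSO)-8αH-labd-6-ene
Conditions: Bu3SnH, AIBN (cat), toluene, 100 °C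
Reagents that add atoms: none
Why: In the Barton–McCombie radical deoxygenation the stannyl radical adds to C=S, the non-allylic secondary C11 radical is released and takes hydrogen from Bu3SnH, and no centre is touched (the C13 label changes to S by priority only).

Step 18
Reactants: 27 (13S)-3β,6,15-tris(TBSO)-8αH-labd-6-ene
Product: 28 (13S)-3β,15-bis(TBSO)labd-7-en-6-one
Conditions: Pd(OAc)2 (1.1 equiv), MeCN–CH2Cl2, rt to 40 °C
Reagents that add atoms: none
Why: In the Saegusa–Ito oxidation divalent palladium attacks C7 of the enol ether from the open α face and syn β-hydride elimination of H-8α gives the 7-en-6-one regiospecifically, which erases the C8 centre under neutral conditions that leave H-5 and H-9 alone.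

Step 19
Reactants: 28 (13S)-3β,15-bis(TBSO)labd-7-en-6-one
Product: 29 (13S)-3β,15-bis(TBSO)labd-7-en-6β-ol
Conditions: NaBH4, CeCl3·7H2O, MeOH, −20 to 0 °C
Reagents that add atoms: none
Why: In the Luche 1,2-reduction hydride reaches C6 from the α face because the axial C19 and C20 methyl groups screen the β face, which gives the pseudoaxial 6β-alcohol.

Step 20
Reactants: 29 (13S)-3β,15-bis(TBSO)labd-7-en-6β-ol
Product: 30 (13S)-3β,15-bis(TBSO)labd-7-en-6β-yl methyl carbonate
Conditions: LiN(SiMe3)2, THF, −78 °C; ClCO2Me, −78 to 0 °C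
Reagents that add atoms: methyl chloroformate, COC(=O)Cl
Why: Acylation of the lithium alkoxide with the small chloroformate turns the hindered 6β-hydroxyl into a leaving group that ionises irreversibly on palladium.

Step 21
Reactants: 30 (13S)-3β,15-bis(TBSO)labd-7-en-6β-yl methyl carbonate
Product: 31 (13S)-3β,15-bis(TBSO)labd-7-ene
Conditions: Pd(PPh3)4 (10 mol %), NaBH4, THF, rt to 50 °C
Reagents that add atoms: none
Why: In this Tsuji–Trost-type hydrogenolysis zerovalent palladium ionises the pseudoaxial carbonate from the α face to a C6–C7–C8 π-allyl complex, and a borohydride, unlike formate, delivers hydride to the less substituted terminus C6 as it does in prenyl-type systems, which keeps the trisubstituted C7–C8 alkene in place.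

Step 22
Reactants: 31 (13S)-3β,15-bis(TBSO)labd-7-ene
Product: 32 (13S)-labd-7-ene-3β,15-diol
Conditions: TBAF (excess), THF, 50 °C
Reagents that add atoms: none
Why: Fluoride-mediated desilylation removes both TBS groups, warming serves the hindered C3 ether, and the acid-free medium cannot move the alkene.

Step 23
Reactants: 32 (13S)-labd-7-ene-3β,15-diol
Product: 33 (3S,5R,9S,10R,13S)-labd-7-ene-3,15-diyl diformate
Conditions: AcOCHO (preformed, excess), pyridine, DMAP (cat), CH2Cl2, 0 °C to rt
Reagents that add atoms: acetic formic anhydride, CC(=O)OC=O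
Why: In O-formylation with the mixed anhydride the formyl carbonyl is the more electrophilic one, so the primary C15 and the equatorial C3 hydroxyl groups both become formates under mild base.

Compound list
1 | pent-4-yn-1-ol | C#CCCCO | starting material
2 | dimethyl{(1E)-5-[(dimethylalumanyl)oxy]-2-methylpent-1-en-1-yl}alumane (Al cis to the new methyl) | C/C(CCCO[Al](C)C)=C\[Al](C)C | intermediate
3 | (E)-5-iodo-4-methylpent-4-en-1-ol | OCCC/C(C)=C/I | intermediate
4 | (E)-5-iodo-4-methylpent-4-enal | O=CCC/C(C)=C/I | intermediate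
5 | 3-methylbuta-1,2-diene | CC(C)=C=C | starting material
6 | (3-methylbut-2-en-1-yl)diisopinocampheylborane, Ipc groups from (−)-α-pinene | CC(C)=CCB([C@H]1C[C@H]2C[C@@H]([C@@H]1C)C2(C)C)[C@H]1C[C@H]2C[C@@H]([C@@H]1C)C2(C)C | intermediate
7 | diisopinocampheylborinic ester of alcohol 8 | C=CC(C)(C)[C@@H](OB([C@H]1C[C@H]2C[C@@H]([C@@H]1C)C2(C)C)[C@H]1C[C@H]2C[C@@H]([C@@H]1C)C2(C)C)CC/C(C)=C/I | intermediate
8 | (4S,7E)-8-iodo-3,3,7-trimethylocta-1,7-dien-4-ol | C=CC(C)(C)[C@@H](O)CC/C(C)=C/I | intermediate
9 | (4S,7E)-4-(TBSO)-8-iodo-3,3,7-trimethylocta-1,7-diene | C=CC(C)(C)[C@@H](O[Si](C)(C)C(C)(C)C)CC/C(C)=C/I | intermediate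
10 | 9-[(4S,7E)-4-(TBSO)-8-iodo-3,3,7-trimethyloct-7-en-1-yl]-9-borabicyclo[3.3.1]nonane | C1CC2CCCC(C1)B2CCC(C)(C)[C@@H](O[Si](C)(C)C(C)(C)C)CC/C(C)=C/I | intermediate
11 | (4S,7E)-4-(TBSO)-8-iodo-3,3,7-trimethyloct-7-en-1-ol | OCCC(C)(C)[C@@H](O[Si](C)(C)C(C)(C)C)CC/C(C)=C/I | intermediate
12 | (4S,7E)-4-(TBSO)-8-iodo-3,3,7-trimethyloct-7-enal | O=CCC(C)(C)[C@@H](O[Si](C)(C)C(C)(C)C)CC/C(C)=C/I | intermediate
13 | (E)-1-bromoprop-1-ene | C/C=C/Br | starting material
14 | (E)-prop-1-en-1-yllithium | C/C=C/[Li] | intermediate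
15 | (2E,7S,10E)-7-(TBSO)-11-iodo-6,6,10-trimethylundeca-2,10-dien-4-ol (C4 epimers) | C/C=C/C(O)CC(C)(C)[C@@H](O[Si](C)(C)C(C)(C)C)CC/C(C)=C/I | intermediate
16 | (2E,7S,10E)-7-(TBSO)-11-iodo-6,6,10-trimethylundeca-2,10-dien-4-one | C/C=C/C(=O)CC(C)(C)[C@@H](O[Si](C)(C)C(C)(C)C)CC/C(C)=C/I | intermediate
17 | (2E,4Z,7S,10E)-4,7-bis(TBSO)-11-iodo-6,6,10-trimethylundeca-2,4,10-triene | C/C=C/C(O[Si](C)(C)C(C)(C)C)=C/C(C)(C)[C@@H](O[Si](C)(C)C(C)(C)C)CC/C(C)=C/I | intermediate
18 | methyl hydrogen (R)-3-methylglutarate | COC(=O)C[C@H](C)CC(=O)O | starting material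
19 | methyl (R)-5-hydroxy-3-methylpentanoate | COC(=O)C[C@H](C)CCO | intermediate
20 | methyl (R)-5-(TBSO)-3-methylpentanoate | COC(=O)C[C@H](C)CCO[Si](C)(C)C(C)(C)C | intermediate
21 | (R)-5-(TBSO)-N-methoxy-N,3-dimethylpentanamide | CON(C)C(=O)C[C@H](C)CCO[Si](C)(C)C(C)(C)C | intermediate
22 | alkenyllithium: 17 with Li in place of I, (E)-geometry retained | C/C=C/C(O[Si](C)(C)C(C)(C)C)=C/C(C)(C)[C@@H](O[Si](C)(C)C(C)(C)C)CC/C(C)=C/[Li] | intermediate
23 | (3R,6E,10S,12Z,14E)-1,10,13-tris(TBSO)-3,7,11,11-tetramethylhexadeca-6,12,14-trien-5-one (labdane C3 S, C13 R) | C/C=C/C(O[Si](C)(C)C(C)(C)C)=C/C(C)(C)[C@@H](O[Si](C)(C)C(C)(C)C)CC/C(C)=C/C(=O)C[C@H](C)CCO[Si](C)(C)C(C)(C)C | intermediate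
24 | (13R)-3β,6,15-tris(TBSO)-8αH-labd-6-en-11-one (trans-decalin; 5α-H; 9α-H; 10β-CH3; 8β-CH3) | C[C@H]1C=C(O[Si](C)(C)C(C)(C)C)[C@H]2C(C)(C)[C@@H](O[Si](C)(C)C(C)(C)C)CC[C@]2(C)[C@H]1C(=O)C[C@H](C)CCO[Si](C)(C)C(C)(C)C | intermediate
25 | (13R)-3β,6,15-tris(TBSO)-8αH-labd-6-en-11-ol (C11 epimers) | C[C@H]1C=C(O[Si](C)(C)C(C)(C)C)[C@H]2C(C)(C)[C@@H](O[Si](C)(C)C(C)(C)C)CC[C@]2(C)[C@H]1C(O)C[C@H](C)CCO[Si](C)(C)C(C)(C)C | intermediate
26 | S-methyl xanthate of 25 at O-11 | C[C@H]1C=C(O[Si](C)(C)C(C)(C)C)[C@H]2C(C)(C)[C@@H](O[Si](C)(C)C(C)(C)C)CC[C@]2(C)[C@H]1C(OC(=S)SC)C[C@H](C)CCO[Si](C)(C)C(C)(C)C | intermediate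
27 | (13S)-3β,6,15-tris(TBSO)-8αH-labd-6-ene | C[C@H]1C=C(O[Si](C)(C)C(C)(C)C)[C@H]2C(C)(C)[C@@H](O[Si](C)(C)C(C)(C)C)CC[C@]2(C)[C@H]1CC[C@H](C)CCO[Si](C)(C)C(C)(C)C | intermediate
28 | (13S)-3β,15-bis(TBSO)labd-7-en-6-one | CC1=CC(=O)[C@H]2C(C)(C)[C@@H](O[Si](C)(C)C(C)(C)C)CC[C@]2(C)[C@H]1CC[C@H](C)CCO[Si](C)(C)C(C)(C)C | intermediate
29 | (13S)-3β,15-bis(TBSO)labd-7-en-6β-ol | CC1=C[C@@H](O)[C@H]2C(C)(C)[C@@H](O[Si](C)(C)C(C)(C)C)CC[C@]2(C)[C@H]1CC[C@H](C)CCO[Si](C)(C)C(C)(C)C | intermediate
30 | (13S)-3β,15-bis(TBSO)labd-7-en-6β-yl methyl carbonate | CC1=C[C@@H](OC(=O)OC)[C@H]2C(C)(C)[C@@H](O[Si](C)(C)C(C)(C)C)CC[C@]2(C)[C@H]1CC[C@H](C)CCO[Si](C)(C)C(C)(C)C | intermediate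
31 | (13S)-3β,15-bis(TBSO)labd-7-ene | CC1=CC[C@H]2C(C)(C)[C@@H](O[Si](C)(C)C(C)(C)C)CC[C@]2(C)[C@H]1CC[C@H](C)CCO[Si](C)(C)C(C)(C)C | intermediate
32 | (13S)-labd-7-ene-3β,15-diol | CC1=CC[C@H]2C(C)(C)[C@@H](O)CC[C@]2(C)[C@H]1CC[C@H](C)CCO | intermediate
33 | (3S,5R,9S,10R,13S)-labd-7-ene-3,15-diyl diformate (CNP0137609.1) | CC1=CC[C@H]2C(C)(C)[C@@H](OC=O)CC[C@]2(C)[C@H]1CC[C@H](C)CCOC=O | target

Total step count: 23 steps.
Longest linear sequence: 20 steps (steps 1–9 and 13–23). Steps 10–12 build the side-chain amide in parallel.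

Steps most likely to fail

1. Step 14.
- What may go wrong: the cycloaddition may be too slow at the crowded C5–C10 bond, so that thermal decay of the dienol ether competes. Endo/exo or facial discrimination may also erode at the temperature needed.
- Fallback (a stepwise ionic annulation in place of the pericyclic step): starting from 23, catalytic Tf2NH in CH2Cl2 at −78 °C generates TBSNTf2, which activates the C11 carbonyl. Mukaiyama–Michael addition of C5 to C10, with transfer of the silyl group to O-11, should give the monocyclic enone silyl enol ether F1. On warming, the same catalyst should close C9 onto C8 in a second Mukaiyama–Michael addition that hands the silyl group to O-6. This rejoins the route at 24.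

2. Step 21.
- What may go wrong: ionisation of the hindered carbonate may be slow, or hydride may be delivered to the tertiary terminus C8 with a shift of the alkene to C6–C7.
- Fallback (a radical in place of a π-allyl metal complex): starting from 29, NaH, CS2 and MeI at 0 °C should give the allylic S-methyl xanthate F2. This is reduced at once with Bu3SnH and Et3B/air in toluene at room temperature, so that the [3,3] shift of the xanthate is outrun. That shift would have to form a C8–S bond on the screened β face. The C6–C7–C8 allyl radical should take hydrogen at its less substituted and less hindered end C6. This rejoins the route at 31.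

3. Step 18.
- What may go wrong: palladation of the hindered TBS enol ether may be sluggish, and protodesilylation to the saturated ketone may compete.
- Fallback (selenoxide elimination in place of β-hydride elimination): starting from 27, PhSeCl in CH2Cl2 at −78 °C should attack C7 from the α face and give the 7α-phenylselanyl ketone F3. Oxidation with H2O2 and pyridine at 0 °C should then trigger syn elimination of the selenoxide with the cis-disposed H-8α. This rejoins the route at 28.

Further compounds
F1 | step 14 | ring-A cyclohexane with the C5–C10 bond made: C5 bears the (E)-but-2-enoyl group, C10 bears the methyl group and the C9=C11(OTBS) enol ether side chain | C/C=C/C(=O)[C@H]1C(C)(C)[C@@H](O[Si](C)(C)C(C)(C)C)CC[C@]1(C)C=C(O[Si](C)(C)C(C)(C)C)C[C@H](C)CCO[Si](C)(C)C(C)(C)C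
F2 | step 21 | O-[(13S)-3β,15-bis(TBSO)labd-7-en-6β-yl] S-methyl dithiocarbonate | CC1=C[C@@H](OC(=S)SC)[C@H]2C(C)(C)[C@@H](O[Si](C)(C)C(C)(C)C)CC[C@]2(C)[C@H]1CC[C@H](C)CCO[Si](C)(C)C(C)(C)C
F3 | step 18 | (13S)-3β,15-bis(TBSO)-7α-(phenylselanyl)-8αH-labdan-6-one | C[C@H]1[C@H]([Se]c3ccccc3)C(=O)[C@H]2C(C)(C)[C@@H](O[Si](C)(C)C(C)(C)C)CC[C@]2(C)[C@H]1CC[C@H](C)CCO[Si](C)(C)C(C)(C)C
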